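**Retrosynthetic overview**
- The (2S)-flavanone is opened at O1–C2 to the fully unprotected 2',6'-dihydroxychalcone. The forward reaction is a chalcone-isomerase-type 6-endo oxa-Michael addition in which a chiral bifunctional thiourea must select both the phenol (6'-OH, not the prenyl-flanked 2'-OH) and the enone face.
- The chalcone is cut at Cα=Cβ: Claisen–Schmidt union of a C-prenyl acetophenone with a 2-geranyl isovanillin, run on the lithium polyanions without protecting groups.
- The acetophenone comes from nuclear prenylation of symmetric 2,6-dihydroxy-4-methoxyacetophenone (C3 and C5 are equivalent).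
- The aldehyde comes from isovanillin: EE ether, cooperative ortho-lithiation at C2 with the aldehyde masked in situ, arylcopper SN2 geranylation, acid work-up.
- Ring order: rings A and B are bought; the pyranone ring C is the only ring formed and closes last, where the single stereocentre is set.

The thiourea pseudo-enantiomer that leads to the 2S flavanone is assigned by experiment; the sense is checked by ECD on the first run.

**Route**

Step 1
Reactants: 1 isovanillin (3-hydroxy-4-methoxybenzaldehyde)
Product: 2 3-(1-ethoxyethoxy)-4-methoxybenzaldehyde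
Conditions: ethyl vinyl ether (3 equiv), PPTS (5 mol %), CH2Cl2, rt, 6 h
Reagents that add atoms: ethyl vinyl ether, C=COCC
Why: Acid-catalysed addition of the phenol to the vinyl ether (acetal protection) gives a base-stable EE ether that also serves as an ortho-directing group and falls off in dilute acid.

Step 2
Reactants: 2 3-(1-ethoxyethoxy)-4-methoxybenzaldehyde; 3 geranyl bromide ((2E)-1-bromo-3,7-dimethylocta-2,6-diene)
Product: 8 2-[(2E)-3,7-dimethylocta-2,6-dienyl]-3-hydroxy-4-methoxybenzaldehyde, via lithium α-amino alkoxide 4 (not isolated), via C2-aryllithium 5 (not isolated), via C2-arylcopper 6 (not isolated), via geranylated α-amino alkoxide 7 (not isolated)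
Conditions: Me2NCH2CH2N(Me)Li (1.1 equiv, from the amine + n-BuLi), THF, −20 °C; n-BuLi (2.0 equiv), −20 °C, 12 h; CuBr·SMe2 (2.1 equiv), −40 °C; 3 (2.2 equiv), −40 → 0 °C; then 1 M HCl, THF, rt, 1 h
Reagents that add atoms: none
Why: Directed ortho-metalation with in-situ α-amino alkoxide protection of the aldehyde lithiates C2, the only position flanked by both directing groups; the derived arylcopper displaces the primary allylic bromide in an SN2 sense with the E-olefin retained, and dilute acid then releases aldehyde and phenol without touching the geranyl chain.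

Step 3
Reactants: 9 1-(2,6-dihydroxy-4-methoxyphenyl)ethanone; 10 prenyl bromide (1-bromo-3-methylbut-2-ene)
Product: 11 1-[2,6-dihydroxy-4-methoxy-3-(3-methylbut-2-enyl)phenyl]ethanone
Conditions: 10 (1.05 equiv), 10% aq KOH, 0 °C → rt, 4 h; then 1 M HCl to pH 3
Reagents that add atoms: none
Why: Nuclear C-prenylation of the ambident phenoxide in water, where C3 is ortho to one phenoxide and para to the other and C3/C5 are equivalent by symmetry, so only one mono-C-prenyl product can form (expect about 35–45% with recovered 9, O-prenyl and di-C-prenyl by-products).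

Step 4
Reactants: 11 1-[2,6-dihydroxy-4-methoxy-3-(3-methylbut-2-enyl)phenyl]ethanone; 8 2-[(2E)-3,7-dimethylocta-2,6-dienyl]-3-hydroxy-4-methoxybenzaldehyde
Product: 13 (E)-3-[2-((2E)-3,7-dimethylocta-2,6-dienyl)-3-hydroxy-4-methoxyphenyl]-1-[2,6-dihydroxy-4-methoxy-3-(3-methylbut-2-enyl)phenyl]prop-2-en-1-one, via aldol adduct 12 (not isolated)
Conditions: 11, LiHMDS (3.3 equiv), THF, −78 → −20 °C; add lithium phenoxide of 8 (8 + LiHMDS 1.05 equiv, THF, −78 °C); −78 °C → rt, 16 h; pour into ice-cold 1 M HCl; rapid SiO2 chromatography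
Reagents that add atoms: none
Why: Claisen–Schmidt aldol condensation through the lithium polyanion: the phenols are masked as lithium phenoxides, the ketone enolate adds to the non-enolisable aldehyde and the aldolate loses hydroxide by E1cB to the (E)-chalcone, a lithium-amide protocol known for unprotected prenylated polyhydroxyacetophenones; the cold acidic quench keeps the chalcone from cyclising.

Step 5
Reactants: 13 (E)-3-[2-((2E)-3,7-dimethylocta-2,6-dienyl)-3-hydroxy-4-methoxyphenyl]-1-[2,6-dihydroxy-4-methoxy-3-(3-methylbut-2-enyl)phenyl]prop-2-en-1-one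
Product: 14 (2S)-2-[2-((2E)-3,7-dimethylocta-2,6-dienyl)-3-hydroxy-4-methoxyphenyl]-5-hydroxy-7-methoxy-6-(3-methylbut-2-enyl)chroman-4-one
Conditions: quinidine- or quinine-derived thiourea (N-[3,5-bis(trifluoromethyl)phenyl]-N'-(9-deoxy-epi-quinidin-9-yl or 9-deoxy-epi-quinin-9-yl)thiourea, 10 mol %, the pseudo-enantiomer that furnishes the 2S product), PhCl (0.05 M), 0 °C, 48–72 h, Ar, dark; direct SiO2 chromatography, minor regioisomer removed, recrystallise to upgrade ee
Reagents that add atoms: none
Why: Proposed new method: the quinuclidine nitrogen acts as general base on the only freely available phenol (the 6'-OH; the 2'-OH is shielded by the flanking prenyl group and tied up in a buttressed hydrogen bond to the carbonyl) while the thiourea hydrogen-bonds the enone carbonyl, so 6-endo-trig oxa-Michael addition occurs in a tight chiral ion pair on one β-face and sets C2 as S; the closest known reactions are the cinchona-thiourea-catalysed asymmetric intramolecular oxa-Michael cyclisations of 2'-hydroxychalcones and alkylidene β-ketoesters to flavanones and the chalcone isomerase reaction, whereas selection between two free phenols of an unprotected 2',6'-dihydroxychalcone is untested.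

**Compound list**
1 | isovanillin (3-hydroxy-4-methoxybenzaldehyde) | O=Cc1ccc(OC)c(O)c1 | starting material
2 | 3-(1-ethoxyethoxy)-4-methoxybenzaldehyde (racemic at the acetal carbon) | O=Cc1ccc(OC)c(OC(C)OCC)c1 | intermediate
3 | geranyl bromide, (2E)-1-bromo-3,7-dimethylocta-2,6-diene | BrC/C=C(\C)CCC=C(C)C | starting material
4 | lithium α-amino alkoxide from 2 and lithium [2-(dimethylamino)ethyl](methyl)amide (stereocentres unassigned) | [Li]OC(N(C)CCN(C)C)c1ccc(OC)c(OC(C)OCC)c1 | intermediate
5 | C2-aryllithium of 4 (lithium between the amino alkoxide carbon and the OEE group) | [Li]OC(N(C)CCN(C)C)c1ccc(OC)c(OC(C)OCC)c1[Li] | intermediate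
6 | C2-arylcopper(I) derived from 5 | [Li]OC(N(C)CCN(C)C)c1ccc(OC)c(OC(C)OCC)c1[Cu] | intermediate
7 | C2-(E)-geranylated lithium α-amino alkoxide | [Li]OC(N(C)CCN(C)C)c1ccc(OC)c(OC(C)OCC)c1C/C=C(\C)CCC=C(C)C | intermediate
8 | 2-[(2E)-3,7-dimethylocta-2,6-dienyl]-3-hydroxy-4-methoxybenzaldehyde | O=Cc1ccc(OC)c(O)c1C/C=C(\C)CCC=C(C)C | intermediate
9 | 1-(2,6-dihydroxy-4-methoxyphenyl)ethanone | CC(=O)c1c(O)cc(OC)cc1O | starting material
10 | prenyl bromide, 1-bromo-3-methylbut-2-ene | CC(C)=CCBr | starting material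
11 | 1-[2,6-dihydroxy-4-methoxy-3-(3-methylbut-2-enyl)phenyl]ethanone | CC(=O)c1c(O)cc(OC)c(CC=C(C)C)c1O | intermediate
12 | aldol adduct, 3-[2-((2E)-3,7-dimethylocta-2,6-dienyl)-3-hydroxy-4-methoxyphenyl]-1-[2,6-dihydroxy-4-methoxy-3-(3-methylbut-2-enyl)phenyl]-3-hydroxypropan-1-one (racemic, present as its lithium salt) | O=C(CC(O)c1ccc(OC)c(O)c1C/C=C(\C)CCC=C(C)C)c1c(O)cc(OC)c(CC=C(C)C)c1O | intermediate
13 | (E)-3-[2-((2E)-3,7-dimethylocta-2,6-dienyl)-3-hydroxy-4-methoxyphenyl]-1-[2,6-dihydroxy-4-methoxy-3-(3-methylbut-2-enyl)phenyl]prop-2-en-1-one | O=C(/C=C/c1ccc(OC)c(O)c1C/C=C(\C)CCC=C(C)C)c1c(O)cc(OC)c(CC=C(C)C)c1O | intermediate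
14 | (2S)-2-[2-((2E)-3,7-dimethylocta-2,6-dienyl)-3-hydroxy-4-methoxyphenyl]-5-hydroxy-7-methoxy-6-(3-methylbut-2-enyl)chroman-4-one | COc1ccc([C@@H]2CC(=O)c3c(cc(OC)c(CC=C(C)C)c3O)O2)c(C/C=C(\C)CCC=C(C)C)c1O | target

**Step count**
Total steps: 5. Longest linear sequence: 4 (steps 1, 2, 4, 5 from isovanillin).

**Steps most likely to fail, with fallbacks**

Step 5 (phenol selection and enantioselectivity on the unprotected chalcone). The fallback sets out from 9 and returns at 14; it fixes the regiochemistry with a protecting group and puts the asymmetric cyclisation on a 2'-hydroxy-6'-alkoxychalcone, the class with closer precedent.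
- 9 is mono-O-prenylated (10, K2CO3, acetone, reflux; the second OH stays chelated) to 1-[2-hydroxy-4-methoxy-6-(3-methylbut-2-enyloxy)phenyl]ethanone F1.
- The chelated OH is capped (NaH, MOMCl, DMF) to give 1-[4-methoxy-2-(methoxymethoxy)-6-(3-methylbut-2-enyloxy)phenyl]ethanone F2.
- Para-Claisen–Cope rearrangement (PhNEt2, 200 °C) moves the prenyl group to the carbon para to the ether oxygen, next to the OMOM group, and frees the other phenol: 1-[6-hydroxy-4-methoxy-2-(methoxymethoxy)-3-(3-methylbut-2-enyl)phenyl]ethanone F3.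
- Claisen–Schmidt condensation with 8 (KOH, EtOH/H2O, rt) gives (E)-3-[2-((2E)-3,7-dimethylocta-2,6-dienyl)-3-hydroxy-4-methoxyphenyl]-1-[6-hydroxy-4-methoxy-2-(methoxymethoxy)-3-(3-methylbut-2-enyl)phenyl]prop-2-en-1-one F4, which has a single free A-ring phenol.
- The same thiourea-catalysed oxa-Michael cyclisation, with the pseudo-enantiomer that delivers 2S, can then only give the 6-prenyl series: (2S)-2-[2-((2E)-3,7-dimethylocta-2,6-dienyl)-3-hydroxy-4-methoxyphenyl]-7-methoxy-5-(methoxymethoxy)-6-(3-methylbut-2-enyl)chroman-4-one F5.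
- Brief HCl/MeOH at rt removes the MOM group to give 14.

Step 4 (polyanion aldol with a hindered ortho-geranyl aldehyde, and isolation of a chalcone that can cyclise). The fallback sets out from 11 and returns at 13; it replaces the polyanion chemistry by the classical protected condensation.
- 11 is converted (NaH, MOMCl, DMF) into 1-[4-methoxy-2,6-bis(methoxymethoxy)-3-(3-methylbut-2-enyl)phenyl]ethanone F6.
- Condensation with 8 (KOH, EtOH/H2O, rt) gives (E)-3-[2-((2E)-3,7-dimethylocta-2,6-dienyl)-3-hydroxy-4-methoxyphenyl]-1-[4-methoxy-2,6-bis(methoxymethoxy)-3-(3-methylbut-2-enyl)phenyl]prop-2-en-1-one F7.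
- Short treatment with 3 M HCl in MeOH at rt, monitored so that acid-induced cyclisation does not set in, gives 13.

Step 3 (C- versus O-alkylation and over-prenylation). The fallback sets out from 9 and returns at 11; it replaces phenoxide alkylation by cross-coupling.
- Mono-iodination of 9 (NIS, 1.0 equiv, MeCN, 0 °C; only one kind of ring position is available) gives 1-(2,6-dihydroxy-3-iodo-4-methoxyphenyl)ethanone F8.
- α-Selective Suzuki–Miyaura coupling with commercial prenylboronic acid pinacol ester (Pd-PEPPSI-IPent, aq KOH, THF, 70 °C) gives 11. The prenyl terminus is symmetric, so no olefin-geometry issue arises.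

**Further compounds**
F1 | step 5 | 1-[2-hydroxy-4-methoxy-6-(3-methylbut-2-enyloxy)phenyl]ethanone | CC(=O)c1c(O)cc(OC)cc1OCC=C(C)C
F2 | step 5 | 1-[4-methoxy-2-(methoxymethoxy)-6-(3-methylbut-2-enyloxy)phenyl]ethanone | CC(=O)c1c(OCOC)cc(OC)cc1OCC=C(C)C
F3 | step 5 | 1-[6-hydroxy-4-methoxy-2-(methoxymethoxy)-3-(3-methylbut-2-enyl)phenyl]ethanone | CC(=O)c1c(O)cc(OC)c(CC=C(C)C)c1OCOC
F4 | step 5 | (E)-3-[2-((2E)-3,7-dimethylocta-2,6-dienyl)-3-hydroxy-4-methoxyphenyl]-1-[6-hydroxy-4-methoxy-2-(methoxymethoxy)-3-(3-methylbut-2-enyl)phenyl]prop-2-en-1-one | O=C(/C=C/c1ccc(OC)c(O)c1C/C=C(\C)CCC=C(C)C)c1c(O)cc(OC)c(CC=C(C)C)c1OCOC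
F5 | step 5 | (2S)-2-[2-((2E)-3,7-dimethylocta-2,6-dienyl)-3-hydroxy-4-methoxyphenyl]-7-methoxy-5-(methoxymethoxy)-6-(3-methylbut-2-enyl)chroman-4-one | COc1ccc([C@@H]2CC(=O)c3c(cc(OC)c(CC=C(C)C)c3OCOC)O2)c(C/C=C(\C)CCC=C(C)C)c1O
F6 | step 4 | 1-[4-methoxy-2,6-bis(methoxymethoxy)-3-(3-methylbut-2-enyl)phenyl]ethanone | CC(=O)c1c(OCOC)cc(OC)c(CC=C(C)C)c1OCOC
F7 | step 4 | (E)-3-[2-((2E)-3,7-dimethylocta-2,6-dienyl)-3-hydroxy-4-methoxyphenyl]-1-[4-methoxy-2,6-bis(methoxymethoxy)-3-(3-methylbut-2-enyl)phenyl]prop-2-en-1-one | O=C(/C=C/c1ccc(OC)c(O)c1C/C=C(\C)CCC=C(C)C)c1c(OCOC)cc(OC)c(CC=C(C)C)c1OCOC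
F8 | step 3 | 1-(2,6-dihydroxy-3-iodo-4-methoxyphenyl)ethanone | CC(=O)c1c(O)cc(OC)c(I)c1O
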